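The disconnection cuts the C3–C1′ bond between the benzofuran and the 3,5-dihydroxy-2,4-dimethylphenyl ring together with the O1–C2 bond of the furan ring. The key step exploits the furan enol-ether unit O1–C2=C3: its two vicinal carbons, one carrying the ring oxygen and one the aryl group, are the two carbons of an alkyne. A palladium-catalysed arylative annulation therefore joins an ortho-alkynylphenol (ring A, the benzo ring, carrying the complete propanoate side chain on its C≡C bond) with a fully substituted aryl bromide. It closes the furan ring and forms the hindered C3–C1′ bond in one operation; the precursor is acyclic at the furan. Global O-demethylation finishes the synthesis.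

Key step: step 6

Assumption: the target SMILES carries no stereodescriptor; the molecule has no stereocentre and the C3–C1′ axis is taken as configurationally undefined, so no step has to control configuration.

Step 1
Reactants: 1 2,6-dimethoxytoluene (1,3-dimethoxy-2-methylbenzene)
Product: 3 5-bromo-1,3-dimethoxy-2-methylbenzene, via arylboronate 2 (not isolated)
Conditions: B2pin2 (0.6 equiv), [Ir(OMe)(cod)]2 (cat.), dtbpy, THF, 80 °C; evaporate; then CuBr2, MeOH/H2O, 80 °C
Reagents that add atoms: copper dibromide, [Cu+2].[Br-].[Br-]
Why: Sterically controlled iridium-catalysed C–H borylation of a 1,2,3-trisubstituted arene should take the only C–H bond without an ortho substituent (C5), and CuBr2 then converts the boronate into the bromide (halodeboronation) in the same flask.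

Step 2
Reactants: 3 5-bromo-1,3-dimethoxy-2-methylbenzene
Product: 4 6-bromo-2,4-dimethoxy-3-methylbenzaldehyde
Conditions: Cl2CHOMe, TiCl4, CH2Cl2, 0 °C to rt; then ice/H2O
Reagents that add atoms: dichloromethyl methyl ether, COC(Cl)Cl; water, O
Why: Rieche formylation (electrophilic aromatic substitution); the two free ring positions of 3 are equivalent, each ortho to one methoxy group and para to the other, so only one aldehyde can form.

Step 3
Reactants: 4 6-bromo-2,4-dimethoxy-3-methylbenzaldehyde
Product: 5 1-bromo-3,5-dimethoxy-2,4-dimethylbenzene
Conditions: Et3SiH (excess), TFA, CH2Cl2, 0 °C to rt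
Reagents that add atoms: none
Why: Ionic hydrogenation; the protonated aldehyde and then the benzylic cation, stabilised by the ortho and para methoxy groups, accept hydride from Et3SiH, which should take the formyl group down to methyl without touching the C–Br bond.

Step 4
Reactants: 6 3-methoxy-5-methylphenol
Product: 7 2-iodo-5-methoxy-3-methylphenol
Conditions: I2 (1.0 equiv), NaHCO3, THF/H2O, 0 °C
Reagents that add atoms: iodine, II
Why: Electrophilic iodination of the phenol under bicarbonate should place iodine ortho to the hydroxyl group and para to the methoxy group, by analogy with the behaviour of 3-methoxyphenol, and one equivalent at 0 °C should limit di-iodination.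

Step 5
Reactants: 7 2-iodo-5-methoxy-3-methylphenol; 8 methyl pent-4-ynoate
Product: 9 methyl 5-(2-hydroxy-4-methoxy-6-methylphenyl)pent-4-ynoate
Conditions: Pd(PPh3)2Cl2 (cat.), CuI (cat.), Et3N, THF, degassed, rt
Reagents that add atoms: none
Why: Sonogashira coupling of the aryl iodide with the terminal alkyne; room temperature and a low CuI loading are chosen so that the free ortho hydroxyl group does not add to the new alkyne.

Step 6
Reactants: 9 methyl 5-(2-hydroxy-4-methoxy-6-methylphenyl)pent-4-ynoate; 5 1-bromo-3,5-dimethoxy-2,4-dimethylbenzene
Product: 10 methyl 3-[3-(3,5-dimethoxy-2,4-dimethylphenyl)-6-methoxy-4-methyl-1-benzofuran-2-yl]propanoate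
Conditions: Pd2(dba)3 (cat.), XPhos, K2CO3, MeCN, 90 °C, slow addition of 9
Reagents that add atoms: none
Why: Oxidative addition of the zerovalent palladium–XPhos complex into the C–Br bond of 5 gives an arylpalladium bromide (divalent palladium) that binds the alkyne of 9 as a π-complex; the potassium phenoxide then attacks the alkyne carbon remote from ring A from the face opposite to palladium (anti-oxypalladation), and reductive elimination from the resulting 3-benzofuranyl(aryl)palladium species forms the C3–C1′ bond and returns zerovalent palladium. The closest known reaction type is the Cacchi arylative annulation of ortho-alkynylphenols with aryl halides (oxypalladation–reductive elimination). The furan ring closes in a 5-endo-dig mode at the O1–C2 bond. No stereocentre is created, and the configuration of the new biaryl axis is not controlled. The step needs arylative closure to outrun simple cycloisomerisation of 9 to the 3-unsubstituted benzofuran and O-arylation of the phenol: the bulky, electron-rich XPhos ligand should make oxidative addition to the hindered bromide fast, copper is absent, the medium is aprotic, and 9 is added slowly to the preformed arylpalladium species. Regiochemistry is fixed by the substrate, since the ortho oxygen can reach only the distal alkyne carbon, which leaves palladium and hence the aryl group on the carbon attached to ring A.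

Step 7
Reactants: 10 methyl 3-[3-(3,5-dimethoxy-2,4-dimethylphenyl)-6-methoxy-4-methyl-1-benzofuran-2-yl]propanoate
Product: 11 talarominine A, methyl 3-[3-(3,5-dihydroxy-2,4-dimethylphenyl)-6-hydroxy-4-methyl-1-benzofuran-2-yl]propanoate
Conditions: BBr3 (excess), CH2Cl2, −78 °C to 0 °C; then MeOH, 0 °C to rt
Reagents that add atoms: none
Why: BBr3 demethylation should cleave the three aryl methyl ethers, while the aliphatic methyl ester reacts much more slowly at low temperature and the methanol quench, which generates HBr in MeOH, would return any carboxylic acid to the methyl ester.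

Compound list
1 | 2,6-dimethoxytoluene (1,3-dimethoxy-2-methylbenzene) | COc1cccc(OC)c1C | starting material
2 | 2-(3,5-dimethoxy-4-methylphenyl)-4,4,5,5-tetramethyl-1,3,2-dioxaborolane | COc1cc(B2OC(C)(C)C(C)(C)O2)cc(OC)c1C | intermediate
3 | 5-bromo-1,3-dimethoxy-2-methylbenzene | COc1cc(Br)cc(OC)c1C | intermediate
4 | 6-bromo-2,4-dimethoxy-3-methylbenzaldehyde | COc1cc(Br)c(C=O)c(OC)c1C | intermediate
5 | 1-bromo-3,5-dimethoxy-2,4-dimethylbenzene | COc1cc(Br)c(C)c(OC)c1C | intermediate
6 | 3-methoxy-5-methylphenol | COc1cc(C)cc(O)c1 | starting material
7 | 2-iodo-5-methoxy-3-methylphenol | COc1cc(C)c(I)c(O)c1 | intermediate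
8 | methyl pent-4-ynoate | C#CCCC(=O)OC | starting material
9 | methyl 5-(2-hydroxy-4-methoxy-6-methylphenyl)pent-4-ynoate | COC(=O)CCC#Cc1c(C)cc(OC)cc1O | intermediate
10 | methyl 3-[3-(3,5-dimethoxy-2,4-dimethylphenyl)-6-methoxy-4-methyl-1-benzofuran-2-yl]propanoate | COC(=O)CCc1oc2cc(OC)cc(C)c2c1-c1cc(OC)c(C)c(OC)c1C | intermediate
11 | talarominine A, methyl 3-[3-(3,5-dihydroxy-2,4-dimethylphenyl)-6-hydroxy-4-methyl-1-benzofuran-2-yl]propanoate | COC(=O)CCc1oc2cc(O)cc(C)c2c1-c1cc(O)c(C)c(O)c1C | target

Total step count: 7. Longest linear sequence: 5 steps (steps 1, 2, 3, 6 and 7).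

Steps most likely to fail

Step 6. Cycloisomerisation of 9 without aryl transfer (base-mediated ring closure, or protonolysis before reductive elimination) may outrun oxidative addition to the hindered, electron-rich bromide, and reductive elimination at the crowded C3 position may be slow. The fallback separates the two bond formations and makes the same bond by cross-coupling on a closed furan. Setting out from 9, iodocyclisation (I2, NaHCO3, MeCN, rt) should give methyl 3-(3-iodo-6-methoxy-4-methyl-1-benzofuran-2-yl)propanoate F1. Setting out from 5, Miyaura borylation (B2pin2, Pd(dppf)Cl2, KOAc, dioxane, 90 °C) should give 2-(3,5-dimethoxy-2,4-dimethylphenyl)-4,4,5,5-tetramethyl-1,3,2-dioxaborolane F2. Suzuki–Miyaura coupling of F1 with F2 (Pd(OAc)2, SPhos, K3PO4, toluene/H2O, 100 °C) comes back to the route at 10.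

Step 4. Iodination may occur para to the hydroxyl group or between the two oxygen substituents instead of at the wanted position, or run on to di-iodination. The fallback changes the directing hierarchy by acylating the phenol so that the methoxy group becomes the strongest donor. Setting out from 6, acetylation (Ac2O, pyridine, rt) should give 3-methoxy-5-methylphenyl acetate F3. Iodination para to the methoxy group (NIS, cat. TFA, MeCN, rt) should give 2-iodo-5-methoxy-3-methylphenyl acetate F4. Methanolysis (K2CO3, MeOH, rt) comes back to the route at 7.

Step 5. Oxidative addition to the di-ortho-substituted, electron-rich iodophenol may be slow at room temperature, and on warming the free hydroxyl group may add to the new alkyne under palladium/copper catalysis (premature 5-endo closure to the 3-unsubstituted benzofuran). The fallback masks the oxygen during the alkynylation. Setting out from 7, silylation (TBSCl, imidazole, DMF, rt) should give tert-butyl(2-iodo-5-methoxy-3-methylphenoxy)dimethylsilane F5. Sonogashira coupling with 8 (Pd(PPh3)2Cl2, CuI, Et3N, THF, 50 °C) should give methyl 5-[2-(tert-butyldimethylsilyloxy)-4-methoxy-6-methylphenyl]pent-4-ynoate F6. Buffered desilylation (TBAF, AcOH, THF, 0 °C) comes back to the route at 9.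

Further compounds
F1 | step 6 | methyl 3-(3-iodo-6-methoxy-4-methyl-1-benzofuran-2-yl)propanoate | COC(=O)CCc1oc2cc(OC)cc(C)c2c1I
F2 | step 6 | 2-(3,5-dimethoxy-2,4-dimethylphenyl)-4,4,5,5-tetramethyl-1,3,2-dioxaborolane | COc1cc(B2OC(C)(C)C(C)(C)O2)c(C)c(OC)c1C
F3 | step 4 | 3-methoxy-5-methylphenyl acetate | COc1cc(C)cc(OC(C)=O)c1
F4 | step 4 | 2-iodo-5-methoxy-3-methylphenyl acetate | COc1cc(C)c(I)c(OC(C)=O)c1
F5 | step 5 | tert-butyl(2-iodo-5-methoxy-3-methylphenoxy)dimethylsilane | COc1cc(C)c(I)c(O[Si](C)(C)C(C)(C)C)c1
F6 | step 5 | methyl 5-[2-(tert-butyldimethylsilyloxy)-4-methoxy-6-methylphenyl]pent-4-ynoate | COC(=O)CCC#Cc1c(C)cc(OC)cc1O[Si](C)(C)C(C)(C)C
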